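All runs are simulated with made-up constants; noise was put on by code.

If the next flask is to be finished in 15 min, you must decide how much starting material a charge of free catalyst can carry, and whether a thin charge is worth waiting for.

| setting | dawn | summer | midnight | dusk | teal | violet | blue | red | green |
|---|---|---|---|---|---|---|---|---|---|
| starting material | 0.014 M | 0.022 M | 0.039 M | 0.020 M | 0.020 M | 0.030 M | 0.012 M | 0.020 M | 0.040 M |
| reagent | 0.024 M | 0.024 M | 0.024 M | 0.039 M | 0.0240 M | 0.0400 M | 0.0240 M | 0.0240 M | 0.0500 M |
| free catalyst | 40 µM | 40 µM | 40 µM | 40 µM | 10 µM | 10 µM | 40 µM | 40 µM | 40 µM |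
| remark | run made earlier | run made earlier | run made earlier | run made earlier |  |  |  |  |  |
| time |  |  |  |  | 15 min | 15 min | 15 min | 15 min | 15 min |

- dawn (time / min: target / %, starting material / %): 0.833: 11, 88; 1.50: 19, 81; 3.00: 36, 63; 6.00: 66, 32; 10.0: 96, 3
- summer (time / min: target / %, starting material / %): 2.00: 16, 84; 4.00: 32, 69; 6.00: 44, 58; 8.00: 55, 46; 10.0: 65, 35
- midnight (time / min: target / %, starting material / %): 0.833: 3, 95; 1.50: 5, 93; 3.00: 13, 84; 6.00: 27, 77; 10.0: 36, 62
- dusk (time / min: target / %, starting material / %): 2.00: 17, 83; 4.00: 33, 64; 6.00: 48, 51; 8.00: 60, 39; 10.0: 70, 31

(readings scatter by 1.5 percentage points)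

- the numbers in the tables scatter with a standard deviation of 1.5 percentage points
- no earlier run changes the charge of free catalyst; that part of a forecast is a guess

1. all flasks from highest to lowest amount of target, in percent of the starting material charged, at 15 min (teal / violet / blue / red / green)
2. the amount of target, in percent of the starting material charged of the flask you put first, at 15 min
3. the amount of target, in percent of the starting material charged of the flask you put last, at 15 min

Read the target as a concentration, not a percentage. At 10.0 min, summer holds 0.0143 M, dusk 0.0140 M and midnight 0.0140 M, although their starting material differs. In these runs, then, time matters and the charges hardly do.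

Averaging summer and dusk gives 0.00682 M at 4.00 min and 0.0120 M at 8.00 min, so the second interval makes less than the first. I take the rate as falling exponentially, which gives a decay constant of 0.0664 min⁻¹. Integrating that rate gives a ceiling times one minus exp(−kt), and the ceiling for 40 µM is 0.0293 M.

At 15 min this gives 0.0184 M, the reach: the concentration of target a charge of free catalyst makes by a given time while both charges last. By my reckoning blue, with less starting material than that, finishes, red reaches 92.2 % and green 46.1 %. No run varies the catalyst, so I guess that a quarter of the charge gives a quarter of the reach: teal 23.1 %, violet 15.3 %. My ceiling at 10 µM is 0.00733 M, less than violet's charge of 0.030 M, so for violet I would add catalyst, not time.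

The forecast gives blue > red > green > teal > violet, with 99 % first and 18 % last, calling the reaction “close to zero order in both starting material and reagent”. Its violet stands above mine.

The flasks give blue > red > green > teal > violet, with blue at 99.9 % and violet at 15.2 %.

    starting material + free catalyst → catalyst intermediate A (k = 2780 M⁻¹ s⁻¹)
    catalyst intermediate A → catalyst intermediate B (k = 1.07 s⁻¹)
    reagent + catalyst intermediate B → catalyst intermediate C (k = 3890 M⁻¹ s⁻¹)
    catalyst intermediate C → catalyst intermediate D (k = 15.0 s⁻¹)
    catalyst intermediate D → free catalyst + target (k = 5.46 s⁻¹)
    catalyst intermediate A → spent catalyst (k = 0.00156 s⁻¹)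

In violet at 15.0 min, catalyst intermediate A goes on to catalyst intermediate B 690 times as fast as it goes to spent catalyst, a total turnover number that on 10 µM comes to 0.00686 M, and violet holds 0.00686 M of target at 150 min, with spent catalyst at >99.9 %. At 15 min violet holds 0.00456 M of target beside its scaled reach of 0.00460 M, and the flask like violet but with 4.0 × 10⁻⁵ M of free catalyst holds 0.0181 M beside the reach of 0.0184 M.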